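You want the nucleophile charge, in equivalents of electrophile, that leaves 80% of the electrophile reacted at 40 h.

electrophile 0.010 M; time 40 h

    electrophile + nucleophile → acid set free + target (k1 = 8.2 M⁻¹ h⁻¹)
    nucleophile + acid set free ⇌ protonated nucleophile, settled at all times (K2 = 30000 M⁻¹)
    electrophile + acid set free → side product (k3 = 48 M⁻¹ h⁻¹)
    nucleophile + acid set free ⇌ idle adduct, settled at all times (K4 = 4600 M⁻¹)
    nucleophile → decomposition product (k5 = 2.4 × 10⁻⁴ h⁻¹)

- the equivalents of nucleophile at which the part of the electrophile that has reacted at 40 h is just 80%

- amounts and yields of acid set free count idle adduct too
- the amount of nucleophile is what is sought; it is there from the start
- run time (flask): 40 h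

Two routes use electrophile. Their rate ratio, the selectivity factor, is the rate of the route to target over the rate of the route to side product. Acid is held as protonated nucleophile and idle adduct, so [acid set free] falls as [nucleophile] rises. Let b be free nucleophile and a be bound acid, both in equivalents. The factor then becomes g·b²/a, where g is the first rate constant times the two balance constants added, times the charge of electrophile, over the side-route rate constant. Work in powers of ten:

Row g: 59.1, logarithm 1.77.

Row a, taken as the part wanted: 80%, logarithm −0.0969.

Row b, level routes: logarithm −0.934.

Read the rows downward. The first row is large, and the second barely differs from zero. The third is half their difference, and b enters squared. It gives the crossing level, the free nucleophile at which both routes use electrophile equally: 0.116 equiv. At that level nearly all of the acid is bound, so an electrophile taken by the route to target costs 2 nucleophile, one used and one held. I count every reacted electrophile at that cost, though the route to side product uses acid and so frees bound nucleophile. That makes 1.60 equiv, and adding the crossing level as the free nucleophile left gives my figure, 1.72 equiv.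

The forecast says 1.66 equiv, lower than mine, on the ground that late in the run “the acid-driven side reaction adds to electrophile consumption and gives back nucleophile”.

The simulation gives 1.65 equiv, so the forecast holds. The route to target outran the route to side product by 120 at 4.93 h, but by far less at 40.0 h, at 2.1. Free nucleophile then stood at 9.71% of the charge, or 0.160 equiv, and its square against the crossing level's square gives 1.91.

The constants used here belong to no real substance; what happens was integrated by code.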